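**Plan**

Labels: C7/C7' are the benzylic OCH(Ar) carbons, C8/C8' the ring-fusion CH carbons and C9/C9' the OCH2 carbons of the 3,7-dioxabicyclo[3.3.0]octane. Ring A is O–C7–C8–C8'–C9' and ring B is O–C7'–C8'–C8–C9. The SMILES decodes as 7S,8R,7'S,8'R with both aryl groups exo.
Enabling feature: each fusion carbon C8 and C8' bears exactly one one-carbon branch (C9, C9'). C9–C8–C8'–C9' is therefore a succinate on the backbone C7–C8–C8'–C7' of a 1,4-diarylbut-2-ene-1,4-diol, and two carbonyl carbons added across C8=C8' complete the skeleton.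
Cuts: O–C9' and O–C9 (rings A and B), then C8–C9 and C8'–C9' together, then C8'–C7' (alkenylzinc plus aldehyde), then C7–C8 (alkynylzinc plus aldehyde).
Forward: C7–C8 is made first, then C8'–C7' with the E alkene, then both C9 carbons in one oxidative bis(methoxycarbonylation). Ester reduction and mesylation follow, rings A and B close in one fluoride-triggered double etherification, and debenzylation comes last.
Stereochemistry: C7 comes from (S)-BINOL/Ti(OiPr)4 control and C7' from (−)-MIB control. C8/C8' come from syn addition to the E alkene on the face chosen jointly by C7 and C7'. Both ring closures occur at primary carbons and touch no stereocentre.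

Key step: step 7

Remark: TBS = tert-butyldimethylsilyl, Bn = benzyl, Ms = methanesulfonyl. Descriptors at C7, C7', C8 and C8' change along the route only through priority changes; the spatial arrangement is the same in every SMILES.

Step 1
Reactants: 1 4-(benzyloxy)-3-methoxybenzaldehyde; 2 ethynyltrimethylsilane
Product: 4 (R)-1-[4-(benzyloxy)-3-methoxyphenyl]-3-(trimethylsilyl)prop-2-yn-1-ol, via ethyl(trimethylsilylethynyl)zinc 3 (not isolated)
Conditions: 2, Et2Zn, N-methylimidazole (5 mol%), CH2Cl2, rt; then (S)-BINOL (20 mol%), Ti(OiPr)4 (50 mol%), 1, rt; aq work-up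
Reagents that add atoms: none
Why: BINOL–Ti(OiPr)4-catalysed asymmetric alkynylzinc addition is a reaction type tailored to aromatic aldehydes, and the (S)-BINOL complex should deliver the alkynyl group to the Si face of 1, which sets C7 (descriptor R here only because the silylalkynyl branch outranks the aryl group).

Step 2
Reactants: 4 (R)-1-[4-(benzyloxy)-3-methoxyphenyl]-3-(trimethylsilyl)prop-2-yn-1-ol
Product: 5 (R)-tert-butyl({1-[4-(benzyloxy)-3-methoxyphenyl]-3-(trimethylsilyl)prop-2-yn-1-yl}oxy)dimethylsilane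
Conditions: TBSCl, imidazole, DMF, rt
Reagents that add atoms: tert-butyldimethylsilyl chloride CC(C)(C)[Si](C)(C)Cl
Why: Imidazole-promoted silylation of a secondary alcohol runs under mildly basic conditions that cannot ionise the benzylic propargylic C–O bond, so C7 is kept.

Step 3
Reactants: 5 (R)-tert-butyl({1-[4-(benzyloxy)-3-methoxyphenyl]-3-(trimethylsilyl)prop-2-yn-1-yl}oxy)dimethylsilane
Product: 6 (S)-tert-butyl({1-[4-(benzyloxy)-3-methoxyphenyl]prop-2-yn-1-yl}oxy)dimethylsilane
Conditions: K2CO3 (0.2 equiv), MeOH/THF, rt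
Reagents that add atoms: none
Why: Carbonate-catalysed methanolysis (protiodesilylation) cleaves the alkynyl C–Si bond far faster than the hindered secondary O–Si bond, and the descriptor turns to S only because aryl outranks ethynyl.

Step 4
Reactants: 7 3-hydroxy-4,5-dimethoxybenzaldehyde
Product: 8 3-(benzyloxy)-4,5-dimethoxybenzaldehyde
Conditions: BnBr, K2CO3, DMF, rt
Reagents that add atoms: benzyl bromide BrCc1ccccc1
Why: Williamson ether synthesis on the single phenol, with the aldehyde and the methyl ethers inert to K2CO3.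

Step 5
Reactants: 6 (S)-tert-butyl({1-[4-(benzyloxy)-3-methoxyphenyl]prop-2-yn-1-yl}oxy)dimethylsilane; 8 3-(benzyloxy)-4,5-dimethoxybenzaldehyde
Product: 11 (1S,2E,4S)-1-[3-(benzyloxy)-4,5-dimethoxyphenyl]-4-[4-(benzyloxy)-3-methoxyphenyl]-4-[(tert-butyldimethylsilyl)oxy]but-2-en-1-ol, via alkenyl(dicyclohexyl)borane 9 (not isolated), via alkenyl(methyl)zinc 10 (not isolated)
Conditions: Cy2BH (freshly prepared), toluene, 0 °C to rt; Me2Zn, −78 °C; (−)-MIB [(2S)-3-exo-morpholinoisoborneol, 5 mol%], then 8, −78 to −10 °C; aq work-up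
Reagents that add atoms: none
Why: Syn hydroboration of the terminal alkyne fixes the E geometry, boron-to-zinc exchange gives the alkenylzinc, and the amino-alcohol-catalysed asymmetric alkenylzinc addition to aromatic aldehydes should, with (−)-MIB, strike the Si face of 8 and set C7' as S under catalyst control, so that any minor enantiomer of 6 is carried into a separable diastereomer.

Step 6
Reactants: 11 (1S,2E,4S)-1-[3-(benzyloxy)-4,5-dimethoxyphenyl]-4-[4-(benzyloxy)-3-methoxyphenyl]-4-[(tert-butyldimethylsilyl)oxy]but-2-en-1-ol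
Product: 12 (1S,2E,4S)-1-[4-(benzyloxy)-3-methoxyphenyl]-4-[3-(benzyloxy)-4,5-dimethoxyphenyl]-1,4-bis[(tert-butyldimethylsilyl)oxy]but-2-ene
Conditions: TBSCl, imidazole, DMF, rt
Reagents that add atoms: tert-butyldimethylsilyl chloride CC(C)(C)[Si](C)(C)Cl
Why: The same imidazole-promoted silylation as in step 2 is chosen because it is non-acidic toward the doubly activated allylic benzylic alcohol and because silyl ethers neither coordinate palladium nor leave readily in step 7.

Step 7
Reactants: 12 (1S,2E,4S)-1-[4-(benzyloxy)-3-methoxyphenyl]-4-[3-(benzyloxy)-4,5-dimethoxyphenyl]-1,4-bis[(tert-butyldimethylsilyl)oxy]but-2-ene; 13 carbon monoxide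
Product: 14 dimethyl (2S,3S)-2-{(S)-[4-(benzyloxy)-3-methoxyphenyl][(tert-butyldimethylsilyl)oxy]methyl}-3-{(S)-[3-(benzyloxy)-4,5-dimethoxyphenyl][(tert-butyldimethylsilyl)oxy]methyl}butanedioate
Conditions: Pd(OCOCF3)2 (5 mol%), N,N'-bis(2,6-dimethylphenyl)butane-2,3-diimine (5.5 mol%), p-benzoquinone (1.5 equiv), 2,6-di-tert-butylpyridine (10 mol%), CO (4 bar), MeOH/THF 1:1, 20 °C
Reagents that add atoms: carbon monoxide [C-]#[O+] (compound 13); methanol CO
Why: Proposed new method: methanol and CO turn the diimine-ligated cationic divalent palladium into a Pd–CO2Me species, the C8=C8' alkene inserts into that bond through a four-centre syn transition state, CO inserts into the new secondary Pd–C bond with retention, methanolysis of the acyl releases 14, and benzoquinone returns zerovalent palladium to the divalent state. The closest known reaction type is the diastereospecific oxidative bis-alkoxycarbonylation of simple 1,2-disubstituted alkenes with this catalyst family, which has not been run on an alkene flanked by two oxygenated benzylic stereocentres. No ring closes; the bonds C8–C9 and C8'–C9' and the stereocentres C8 and C8' are made. Their mutual like relation (8S,8'S at the diester stage) follows from suprafacial addition to the E geometry, and their relation to C7 and C7' follows from the alkene face that is attacked. The step needs the Si,Si face: in the staggered transition state each S-configured allylic centre should hold its aryl group antiperiplanar to the forming bond, its C–O bond inside near the alkene plane and its H outside, and because the pseudo-C2 axis stands perpendicular to the alkene plane both centres pick the same face and their preferences multiply. Non-coordinating silyl ethers exclude oxygen-directed delivery to the other face and slow β-oxygen elimination, the chelating ligand and CO pressure leave no free site for β-hydride elimination, and the hindered pyridine buffers the CF3CO2H released from the precatalyst so that the ionisable allylic benzylic ethers survive.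

Step 8
Reactants: 14 dimethyl (2S,3S)-2-{(S)-[4-(benzyloxy)-3-methoxyphenyl][(tert-butyldimethylsilyl)oxy]methyl}-3-{(S)-[3-(benzyloxy)-4,5-dimethoxyphenyl][(tert-butyldimethylsilyl)oxy]methyl}butanedioate
Product: 15 (2R,3R)-2-{(S)-[4-(benzyloxy)-3-methoxyphenyl][(tert-butyldimethylsilyl)oxy]methyl}-3-{(S)-[3-(benzyloxy)-4,5-dimethoxyphenyl][(tert-butyldimethylsilyl)oxy]methyl}butane-1,4-diol
Conditions: iBu2AlH (6 equiv), CH2Cl2, −78 to 0 °C; aq potassium sodium tartrate
Reagents that add atoms: none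
Why: Low-temperature ester reduction with iBu2AlH passes through non-basic aluminium alkoxides, which should avoid epimerisation at C8/C8', retro-aldol cleavage and 1,3-silyl migration while benzyl and silyl ethers stay intact.

Step 9
Reactants: 15 (2R,3R)-2-{(S)-[4-(benzyloxy)-3-methoxyphenyl][(tert-butyldimethylsilyl)oxy]methyl}-3-{(S)-[3-(benzyloxy)-4,5-dimethoxyphenyl][(tert-butyldimethylsilyl)oxy]methyl}butane-1,4-diol
Product: 16 (2R,3R)-2-{(S)-[4-(benzyloxy)-3-methoxyphenyl][(tert-butyldimethylsilyl)oxy]methyl}-3-{(S)-[3-(benzyloxy)-4,5-dimethoxyphenyl][(tert-butyldimethylsilyl)oxy]methyl}butane-1,4-diyl dimethanesulfonate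
Conditions: MsCl, Et3N, CH2Cl2, 0 °C
Reagents that add atoms: methanesulfonyl chloride CS(=O)(=O)Cl
Why: Sulfonylation of the two primary alcohols with MsCl/Et3N is routine and no other nucleophilic group is free.

Step 10
Reactants: 16 (2R,3R)-2-{(S)-[4-(benzyloxy)-3-methoxyphenyl][(tert-butyldimethylsilyl)oxy]methyl}-3-{(S)-[3-(benzyloxy)-4,5-dimethoxyphenyl][(tert-butyldimethylsilyl)oxy]methyl}butane-1,4-diyl dimethanesulfonate
Product: 19 (1S,3aR,4S,6aR)-1-[4-(benzyloxy)-3-methoxyphenyl]-4-[3-(benzyloxy)-4,5-dimethoxyphenyl]tetrahydro-1H,3H-furo[3,4-c]furan, via desilylated diol bis(mesylate) 17 (not isolated), via monocyclic tetrahydrofuran mesylate 18 (not isolated)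
Conditions: Bu4NF (3 equiv), THF, 0 to 40 °C
Reagents that add atoms: none
Why: Fluoride desilylation frees each benzylic alkoxide, which closes its ring by intramolecular Williamson etherification in the 5-exo-tet mode on the distal primary mesylate (O on C7 to C9' for ring A, O on C7' to C9 for ring B) rather than the 4-exo-tet mode on the proximal one, and since bonds form only at C9 and C9' all four stereocentres are retained and the like C8/C8' relation enforces the cis fusion.

Step 11
Reactants: 19 (1S,3aR,4S,6aR)-1-[4-(benzyloxy)-3-methoxyphenyl]-4-[3-(benzyloxy)-4,5-dimethoxyphenyl]tetrahydro-1H,3H-furo[3,4-c]furan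
Product: 20 5-[(1S,3aR,4S,6aR)-4-(4-hydroxy-3-methoxyphenyl)tetrahydro-1H,3H-furo[3,4-c]furan-1-yl]-2,3-dimethoxyphenol (CNP0324902.1)
Conditions: H2 (1 atm), 10% Pd/C, EtOAc, rt
Reagents that add atoms: none
Why: Catalytic hydrogenolysis cleaves aryl benzyl ethers much faster than the cyclic benzylic C7–O and C7'–O bonds in a neutral aprotic solvent, so stopping at consumption of 19 should give 20 without ring opening or epimerisation.

**Compound list**

1 | 4-(benzyloxy)-3-methoxybenzaldehyde | COc1cc(C=O)ccc1OCc1ccccc1 | starting material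
2 | ethynyltrimethylsilane | C#C[Si](C)(C)C | starting material
3 | ethyl(trimethylsilylethynyl)zinc | CC[Zn]C#C[Si](C)(C)C | intermediate
4 | (R)-1-[4-(benzyloxy)-3-methoxyphenyl]-3-(trimethylsilyl)prop-2-yn-1-ol | COc1cc([C@@H](O)C#C[Si](C)(C)C)ccc1OCc1ccccc1 | intermediate
5 | (R)-tert-butyl({1-[4-(benzyloxy)-3-methoxyphenyl]-3-(trimethylsilyl)prop-2-yn-1-yl}oxy)dimethylsilane | COc1cc([C@@H](O[Si](C)(C)C(C)(C)C)C#C[Si](C)(C)C)ccc1OCc1ccccc1 | intermediate
6 | (S)-tert-butyl({1-[4-(benzyloxy)-3-methoxyphenyl]prop-2-yn-1-yl}oxy)dimethylsilane | COc1cc([C@@H](O[Si](C)(C)C(C)(C)C)C#C)ccc1OCc1ccccc1 | intermediate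
7 | 3-hydroxy-4,5-dimethoxybenzaldehyde | COc1cc(C=O)cc(O)c1OC | starting material
8 | 3-(benzyloxy)-4,5-dimethoxybenzaldehyde | COc1cc(C=O)cc(OCc2ccccc2)c1OC | intermediate
9 | {(1E,3S)-3-[4-(benzyloxy)-3-methoxyphenyl]-3-[(tert-butyldimethylsilyl)oxy]prop-1-en-1-yl}dicyclohexylborane | COc1cc([C@@H](O[Si](C)(C)C(C)(C)C)/C=C/B(C2CCCCC2)C2CCCCC2)ccc1OCc1ccccc1 | intermediate
10 | {(1E,3S)-3-[4-(benzyloxy)-3-methoxyphenyl]-3-[(tert-butyldimethylsilyl)oxy]prop-1-en-1-yl}(methyl)zinc | COc1cc([C@@H](O[Si](C)(C)C(C)(C)C)/C=C/[Zn]C)ccc1OCc1ccccc1 | intermediate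
11 | (1S,2E,4S)-1-[3-(benzyloxy)-4,5-dimethoxyphenyl]-4-[4-(benzyloxy)-3-methoxyphenyl]-4-[(tert-butyldimethylsilyl)oxy]but-2-en-1-ol | COc1cc([C@@H](O[Si](C)(C)C(C)(C)C)/C=C/[C@H](O)c2cc(OCc3ccccc3)c(OC)c(OC)c2)ccc1OCc1ccccc1 | intermediate
12 | (1S,2E,4S)-1-[4-(benzyloxy)-3-methoxyphenyl]-4-[3-(benzyloxy)-4,5-dimethoxyphenyl]-1,4-bis[(tert-butyldimethylsilyl)oxy]but-2-ene | COc1cc([C@@H](O[Si](C)(C)C(C)(C)C)/C=C/[C@H](O[Si](C)(C)C(C)(C)C)c2cc(OCc3ccccc3)c(OC)c(OC)c2)ccc1OCc1ccccc1 | intermediate
13 | carbon monoxide | [C-]#[O+] | starting material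
14 | dimethyl (2S,3S)-2-{(S)-[4-(benzyloxy)-3-methoxyphenyl][(tert-butyldimethylsilyl)oxy]methyl}-3-{(S)-[3-(benzyloxy)-4,5-dimethoxyphenyl][(tert-butyldimethylsilyl)oxy]methyl}butanedioate | COc1cc([C@@H](O[Si](C)(C)C(C)(C)C)[C@@H](C(=O)OC)[C@H](C(=O)OC)[C@H](O[Si](C)(C)C(C)(C)C)c2cc(OCc3ccccc3)c(OC)c(OC)c2)ccc1OCc1ccccc1 | intermediate
15 | (2R,3R)-2-{(S)-[4-(benzyloxy)-3-methoxyphenyl][(tert-butyldimethylsilyl)oxy]methyl}-3-{(S)-[3-(benzyloxy)-4,5-dimethoxyphenyl][(tert-butyldimethylsilyl)oxy]methyl}butane-1,4-diol | COc1cc([C@@H](O[Si](C)(C)C(C)(C)C)[C@@H](CO)[C@H](CO)[C@H](O[Si](C)(C)C(C)(C)C)c2cc(OCc3ccccc3)c(OC)c(OC)c2)ccc1OCc1ccccc1 | intermediate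
16 | 1,4-dimethanesulfonate of 15, (2R,3R) with both carbinol centres S | COc1cc([C@@H](O[Si](C)(C)C(C)(C)C)[C@@H](COS(C)(=O)=O)[C@H](COS(C)(=O)=O)[C@H](O[Si](C)(C)C(C)(C)C)c2cc(OCc3ccccc3)c(OC)c(OC)c2)ccc1OCc1ccccc1 | intermediate
17 | (2R,3R)-2-{(S)-[4-(benzyloxy)-3-methoxyphenyl](hydroxy)methyl}-3-{(S)-[3-(benzyloxy)-4,5-dimethoxyphenyl](hydroxy)methyl}butane-1,4-diyl dimethanesulfonate | COc1cc([C@@H](O)[C@@H](COS(C)(=O)=O)[C@H](COS(C)(=O)=O)[C@H](O)c2cc(OCc3ccccc3)c(OC)c(OC)c2)ccc1OCc1ccccc1 | intermediate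
18 | [(2S,3R,4R)-2-[4-(benzyloxy)-3-methoxyphenyl]-4-{(S)-[3-(benzyloxy)-4,5-dimethoxyphenyl](hydroxy)methyl}tetrahydrofuran-3-yl]methyl methanesulfonate | COc1cc([C@H]2OC[C@H]([C@H](O)c3cc(OCc4ccccc4)c(OC)c(OC)c3)[C@@H]2COS(C)(=O)=O)ccc1OCc1ccccc1 | intermediate
19 | (1S,3aR,4S,6aR)-1-[4-(benzyloxy)-3-methoxyphenyl]-4-[3-(benzyloxy)-4,5-dimethoxyphenyl]tetrahydro-1H,3H-furo[3,4-c]furan | COc1cc([C@H]2OC[C@H]3[C@@H]2CO[C@@H]3c2cc(OCc3ccccc3)c(OC)c(OC)c2)ccc1OCc1ccccc1 | intermediate
20 | 5-[(1S,3aR,4S,6aR)-4-(4-hydroxy-3-methoxyphenyl)tetrahydro-1H,3H-furo[3,4-c]furan-1-yl]-2,3-dimethoxyphenol | COc1cc([C@H]2OC[C@H]3[C@@H]2CO[C@@H]3c2cc(O)c(OC)c(OC)c2)ccc1O | target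

Total step count: 11. Longest linear sequence: 10 steps (1 to 20 through steps 1–3 and 5–11).

**Steps most likely to fail**

Step 7. Several things could go wrong:
- The hindered, inductively deactivated alkene may insert too slowly.
- The two alkene faces may be poorly differentiated.
- β-Oxygen elimination from the alkylpalladium may compete with CO insertion.
- Methanolysis of the allylic benzylic silyl ethers may set in.

The fallback sets out from 12 and returns at 15, so step 8 is skipped. It makes the same two C–C bonds with boron instead of palladium and CO. Syn diboration of 12 with bis(catecholato)diboron under Rh(acac)(nbd) and the Quinap enantiomer matched to the Si,Si face should give the bis(catechol boronate) F1. This is a known reaction type for E-1,2-disubstituted alkenes. Exchange with pinacol gives the bis(pinacol boronate) F2. Double Matteson homologation with ClCH2Li (from BrCH2Cl and nBuLi, THF, −78 °C) inserts one CH2 into each C–B bond with retention and gives the bis(boronylmethyl) compound F3. Oxidation with NaOH/H2O2 then delivers 15. Face selection is then set mainly by the ligand.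

Step 5. Boron-to-zinc exchange may be incomplete, methyl transfer may compete, and the many Lewis-basic ethers may erode catalyst control. The fallback sets out from 6 and 8 and returns at 11. It replaces alkenyl transfer by alkynyl transfer followed by trans reduction. Et2Zn with N-methylimidazole converts 6 into the ethylzinc acetylide F4. Under the (S)-BINOL/Ti(OiPr)4 system of step 1, F4 should add to the Si face of 8 to give the propargylic alcohol F5. Hydroxyl-directed trans-hydroalumination with NaAlH2(OCH2CH2OMe)2 in THF, followed by protonolysis, gives 11.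

Step 10. Fluoride may substitute the primary mesylates before the hindered benzylic silyl ethers are cleaved, elimination may intervene, or the second closure may stall. The fallback sets out from 15 and returns at 19, so step 9 is skipped. It reverses the polarity of the ring closure. Bu4NF removes both silyl groups from 15 to give the tetraol F6. Catalytic camphorsulfonic acid in CH2Cl2 then ionises each electron-rich benzylic alcohol, and the distal primary hydroxyl captures the cation. This known cyclodehydration of lignan tetraols is reversible and should settle on the diequatorial isomer 19, with C7 and C7' then dictated by C8 and C8'.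

**Further compounds**

F1 | step 7 | (1S,2S,3S,4S)-1-[4-(benzyloxy)-3-methoxyphenyl]-4-[3-(benzyloxy)-4,5-dimethoxyphenyl]-1,4-bis[(tert-butyldimethylsilyl)oxy]-2,3-bis(1,3,2-benzodioxaborol-2-yl)butane | COc1cc([C@@H](O[Si](C)(C)C(C)(C)C)[C@@H](B2Oc3ccccc3O2)[C@H](B2Oc3ccccc3O2)[C@H](O[Si](C)(C)C(C)(C)C)c2cc(OCc3ccccc3)c(OC)c(OC)c2)ccc1OCc1ccccc1
F2 | step 7 | (1S,2S,3S,4S)-1-[4-(benzyloxy)-3-methoxyphenyl]-4-[3-(benzyloxy)-4,5-dimethoxyphenyl]-1,4-bis[(tert-butyldimethylsilyl)oxy]-2,3-bis(4,4,5,5-tetramethyl-1,3,2-dioxaborolan-2-yl)butane | COc1cc([C@@H](O[Si](C)(C)C(C)(C)C)[C@@H](B2OC(C)(C)C(C)(C)O2)[C@H](B2OC(C)(C)C(C)(C)O2)[C@H](O[Si](C)(C)C(C)(C)C)c2cc(OCc3ccccc3)c(OC)c(OC)c2)ccc1OCc1ccccc1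
F3 | step 7 | (1S,2S,3S,4S)-1-[4-(benzyloxy)-3-methoxyphenyl]-4-[3-(benzyloxy)-4,5-dimethoxyphenyl]-1,4-bis[(tert-butyldimethylsilyl)oxy]-2,3-bis[(4,4,5,5-tetramethyl-1,3,2-dioxaborolan-2-yl)methyl]butane | COc1cc([C@@H](O[Si](C)(C)C(C)(C)C)[C@@H](CB2OC(C)(C)C(C)(C)O2)[C@H](CB2OC(C)(C)C(C)(C)O2)[C@H](O[Si](C)(C)C(C)(C)C)c2cc(OCc3ccccc3)c(OC)c(OC)c2)ccc1OCc1ccccc1
F4 | step 5 | {(3R)-3-[4-(benzyloxy)-3-methoxyphenyl]-3-[(tert-butyldimethylsilyl)oxy]prop-1-yn-1-yl}(ethyl)zinc | COc1cc([C@@H](O[Si](C)(C)C(C)(C)C)C#C[Zn]CC)ccc1OCc1ccccc1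
F5 | step 5 | (1R,4R)-1-[3-(benzyloxy)-4,5-dimethoxyphenyl]-4-[4-(benzyloxy)-3-methoxyphenyl]-4-[(tert-butyldimethylsilyl)oxy]but-2-yn-1-ol | COc1cc([C@@H](O[Si](C)(C)C(C)(C)C)C#C[C@H](O)c2cc(OCc3ccccc3)c(OC)c(OC)c2)ccc1OCc1ccccc1
F6 | step 10 | (1S,2R,3R,4S)-1-[4-(benzyloxy)-3-methoxyphenyl]-4-[3-(benzyloxy)-4,5-dimethoxyphenyl]-2,3-bis(hydroxymethyl)butane-1,4-diol | COc1cc([C@@H](O)[C@@H](CO)[C@H](CO)[C@H](O)c2cc(OCc3ccccc3)c(OC)c(OC)c2)ccc1OCc1ccccc1
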